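**Plan**
- Retrosynthesis: the C4–Br bond is cut first (back to a C4 alcohol, then a ketone masked as a dioxolane), then the C9=C13 bond (Wittig) and the C7=C8 unsaturation (ketone dehydrogenation). The spiro ketone is opened by a retro-oxy-Cope shift (C6–C11 cut, C9–C12 rejoined), the vinyl–C9 bond is cut, and the two C5–CH3 bonds lead back to 6-methoxy-2-tetralone.
- Enabling feature: ring A is C1–C6 (C1=C12H2, C4–Br, gem-dimethyl C5, spiro C6) and ring B is C6–C11 (C7=C8, C9=C13HBr). The methylene carbon C12 and the oxidised carbon C9 are linked through C1, C6 and C11–C10 exactly as a [3,3] shift of a diene C11=C10–C9(O)–C12–C1=C6 leaves them.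
- Forward: ring A is the saturated ring of the tetralone. Birch reduction turns the anisole ring into an octalin, a vinyl group is added at C9, and ring B closes in the anionic oxy-Cope step while the old carbocycle opens to leave C1=C12. The diene and the bromide follow.
- Stereochemistry: C6 (S) comes from enantiotopic-group-selective deprotonation of the achiral spiro ketone by a chiral lithium amide. C4 (R) comes from a CBS reduction under reagent control followed by SN2 inversion with bromide. The 9Z geometry comes from the Wittig bromomethylenation.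

Key step: step 6

Remark: all spiro compounds carry the target locants (ring A C1–C6, ring B C6–C11, C12 the methylidene carbon, C13 the bromomethylidene carbon).
Assumption: the lithium (R,R)-amide is taken to distinguish the two axial α-hydrogens of ring B in the same sense as in 4-tert-butylcyclohexanone; if the opposite sense is found, the (S,S)-amide is used.

Step 1
Reactants: 1 6-methoxy-2-tetralone (6-methoxy-3,4-dihydronaphthalen-2(1H)-one); 2 iodomethane
Product: 4 6-methoxy-1,1-dimethyl-3,4-dihydronaphthalen-2(1H)-one, via 6-methoxy-1-methyl-2-tetralone 3 (not isolated)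
Conditions: KOtBu (2.2 equiv), MeI (2.5 equiv), t-BuOH/THF, 0 °C → rt
Reagents that add atoms: iodomethane, CI
Why: Enolate C-alkylation; C1 is both benzylic and α to the carbonyl, so both methyl groups enter there and alkylation stops at the quaternary carbon.

Step 2
Reactants: 4 6-methoxy-1,1-dimethyl-3,4-dihydronaphthalen-2(1H)-one
Product: 5 2,2-ethylenedioxy-6-methoxy-1,1-dimethyl-1,2,3,4-tetrahydronaphthalene
Conditions: HOCH2CH2OH, TsOH·H2O (cat.), benzene, reflux (Dean–Stark)
Reagents that add atoms: ethylene glycol, OCCO
Why: Acid-catalysed ketalisation with azeotropic removal of water; the dioxolane masks the later C4 carbonyl through the reductive, organometallic and basic steps.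

Step 3
Reactants: 5 2,2-ethylenedioxy-6-methoxy-1,1-dimethyl-1,2,3,4-tetrahydronaphthalene
Product: 6 2,2-ethylenedioxy-6-methoxy-1,1-dimethyl-1,2,3,4,5,8-hexahydronaphthalene
Conditions: Li, NH3(l), THF, t-BuOH, −78 → −33 °C; then NH4Cl
Reagents that add atoms: none
Why: Birch reduction; the anisole ring takes up hydrogen at the two carbons that carry neither methoxy nor alkyl groups (C5 and C8), leaving the enol ether and the tetrasubstituted ring-fusion alkene.

Step 4
Reactants: 6 2,2-ethylenedioxy-6-methoxy-1,1-dimethyl-1,2,3,4,5,8-hexahydronaphthalene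
Product: 7 6,6-ethylenedioxy-5,5-dimethyl-3,4,5,6,7,8-hexahydronaphthalen-2(1H)-one
Conditions: (CO2H)2·2H2O, acetone/H2O, rt
Reagents that add atoms: water, O
Why: Mild enol ether hydrolysis with oxalic acid, which should give the non-conjugated β,γ-enone and leave the hindered dioxolane intact, as in the corresponding Birch-derived steroid dienol ethers.

Step 5
Reactants: 7 6,6-ethylenedioxy-5,5-dimethyl-3,4,5,6,7,8-hexahydronaphthalen-2(1H)-one; 8 vinylmagnesium bromide
Product: 9 2-ethenyl-6,6-ethylenedioxy-5,5-dimethyl-1,2,3,4,5,6,7,8-octahydronaphthalen-2-ol (racemic)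
Conditions: CH2=CHMgBr, CeCl3 (anhydrous), THF, −78 °C; then sat. aq. NH4Cl
Reagents that add atoms: vinylmagnesium bromide, C=C[Mg]Br
Why: 1,2-addition of an organocerium reagent, which is nucleophilic but weakly basic and so should not enolise the ketone toward the ring alkene.

Step 6
Reactants: 9 2-ethenyl-6,6-ethylenedioxy-5,5-dimethyl-1,2,3,4,5,6,7,8-octahydronaphthalen-2-ol
Product: 12 4,4-ethylenedioxy-5,5-dimethyl-1-methylidenespiro[5.5]undecan-9-one, via tertiary potassium alkoxide 10 (not isolated), via spirocyclic potassium enolate 11 (not isolated)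
Conditions: KH, 18-crown-6, THF, 0 → 60 °C; then sat. aq. NH4Cl, 0 °C
Reagents that add atoms: none
Why: KH with 18-crown-6 gives the free alkoxide 10, whose cyclohexene ring C9–C12–C1=C6–C7–C8 can reach a boat that holds the vinyl group over C6, and the 1,5-diene C11=C10–C9–C12–C1=C6 then undergoes a concerted [3,3] shift (anionic oxy-Cope rearrangement) that forms C6–C11 and breaks C9–C12. The closest known reactions are the alkoxide-accelerated oxy-Cope rearrangements of 1-vinylcyclohex-3-en-1-ols and 2-vinylbicyclo[2.2.2]oct-5-en-2-ols through the same boat array; the only extension is that the receiving carbon C6 sits beside the gem-dimethyl carbon C5. Ring B (C6–C7–C8–C9–C10–C11) closes in sigmatropic fashion as an enolate while the old carbocycle opens, which leaves C1=C12 as the exocyclic methylene. No stereocentre results, because protonation of enolate 11 gives a ketone whose two ring B arms are identical, so C6 is only prochiral. The step needs the [3,3] path to win over a [1,3] shift or alkoxide fragmentation: the vinyl terminus cannot reach C12 in a cyclic array, the crown ether loosens the ion pair and lowers the barrier of the concerted path, and enolate formation makes the shift irreversible.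

Step 7
Reactants: 12 4,4-ethylenedioxy-5,5-dimethyl-1-methylidenespiro[5.5]undecan-9-one
Product: 14 (6S)-4,4-ethylenedioxy-5,5-dimethyl-1-methylidene-9-(trimethylsilyloxy)spiro[5.5]undec-8-ene, via lithium enolate 13 (not isolated)
Conditions: (R,R)-bis(1-phenylethyl)amine, n-BuLi, LiCl, THF, −78 °C; then 12 and Me3SiCl, −100 → −78 °C
Reagents that add atoms: chlorotrimethylsilane, C[Si](C)(C)Cl
Why: Enantiotopic-group-selective deprotonation by a chiral lithium amide with internal silyl quench; ring B is held in the chair with the quaternary C5 equatorial, so the base should pick one of the two axial α-hydrogens as it does in 4-tert-butylcyclohexanone, which puts the enol double bond in the arm that becomes C7–C8 and fixes C6 as S.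

Step 8
Reactants: 14 (6S)-4,4-ethylenedioxy-5,5-dimethyl-1-methylidene-9-(trimethylsilyloxy)spiro[5.5]undec-8-ene
Product: 15 (6S)-4,4-ethylenedioxy-5,5-dimethyl-1-methylidenespiro[5.5]undec-7-en-9-one
Conditions: Pd(OAc)2 (1.05 equiv), MeCN, rt
Reagents that add atoms: none
Why: Saegusa–Ito oxidation; palladation of the silyl enol ether at C8 and β-hydride elimination toward C7 place the enone double bond in the arm chosen in step 7, so the C6 configuration is carried over unchanged.

Step 9
Reactants: 15 (6S)-4,4-ethylenedioxy-5,5-dimethyl-1-methylidenespiro[5.5]undec-7-en-9-one; 16 (bromomethyl)triphenylphosphonium bromide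
Product: 17 (6S,9Z)-9-(bromomethylidene)-4,4-ethylenedioxy-5,5-dimethyl-1-methylidenespiro[5.5]undec-7-ene
Conditions: Ph3P+CH2Br Br−, KOtBu, THF, −78 → 0 °C; 9E isomer removed on AgNO3-impregnated silica
Reagents that add atoms: (bromomethyl)triphenylphosphonium bromide, BrC[P+](c1ccccc1)(c1ccccc1)c1ccccc1.[Br-]
Why: Wittig bromomethylenation of the enone carbonyl; the bromine is expected to settle beside the flat C8–H position and away from the C10 methylene, since halomethylene ylides place the halogen away from the more encumbered α-carbon of a cyclic ketone, giving mainly the 9Z diene.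

Step 10
Reactants: 17 (6S,9Z)-9-(bromomethylidene)-4,4-ethylenedioxy-5,5-dimethyl-1-methylidenespiro[5.5]undec-7-ene
Product: 18 (6S,9Z)-9-(bromomethylidene)-5,5-dimethyl-1-methylidenespiro[5.5]undec-7-en-4-one
Conditions: pyridinium p-toluenesulfonate, acetone/H2O, 50 °C
Reagents that add atoms: water, O
Why: Acid-catalysed ketal hydrolysis under buffered conditions, mild enough to leave the exocyclic alkene, the bromodiene and the C6 centre untouched.

Step 11
Reactants: 18 (6S,9Z)-9-(bromomethylidene)-5,5-dimethyl-1-methylidenespiro[5.5]undec-7-en-4-one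
Product: 19 (4S,6S,9Z)-9-(bromomethylidene)-5,5-dimethyl-1-methylidenespiro[5.5]undec-7-en-4-ol
Conditions: (R)-Me-CBS [(3aR)-tetrahydro-1-methyl-3,3-diphenyl-1H,3H-pyrrolo[1,2-c][1,3,2]oxazaborole] (0.2 equiv), catecholborane, toluene, −78 → −40 °C; aqueous work-up
Reagents that add atoms: none
Why: Corey–Bakshi–Shibata reduction; the oxazaborolidine binds the carbonyl anti to the quaternary C5 (large group) and delivers hydride to give the 4S alcohol under reagent control, catecholborane at low temperature spares the 1,1-disubstituted alkene, and any 6R material from step 7 becomes a separable diastereomer here.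

Step 12
Reactants: 19 (4S,6S,9Z)-9-(bromomethylidene)-5,5-dimethyl-1-methylidenespiro[5.5]undec-7-en-4-ol
Product: 20 (4R,6S,9Z)-4-bromo-9-(bromomethylidene)-5,5-dimethyl-1-methylidenespiro[5.5]undec-7-ene
Conditions: PPh3, CBr4, CH2Cl2, 0 °C → rt
Reagents that add atoms: carbon tetrabromide, BrC(Br)(Br)Br
Why: Appel reaction; bromide attacks the phosphorus-activated C4–O carbon from the rear (SN2), so the 4S alcohol gives the 4R bromide, a substitution next to a gem-dimethyl carbon that is known in bromoterpenoid work when the leaving group can stand axial.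

**Compound list**
1 | 6-methoxy-2-tetralone | O=C1CCc2cc(OC)ccc2C1 | starting material
2 | iodomethane | CI | starting material
3 | 6-methoxy-1-methyl-2-tetralone (racemic) | COc1ccc2c(c1)CCC(=O)C2C | intermediate (not isolated)
4 | 6-methoxy-1,1-dimethyl-3,4-dihydronaphthalen-2(1H)-one | COc1ccc2c(c1)CCC(=O)C2(C)C | intermediate
5 | 2,2-ethylenedioxy-6-methoxy-1,1-dimethyl-1,2,3,4-tetrahydronaphthalene | COc1ccc2c(c1)CCC3(OCCO3)C2(C)C | intermediate
6 | 2,2-ethylenedioxy-6-methoxy-1,1-dimethyl-1,2,3,4,5,8-hexahydronaphthalene | COC1=CCC2=C(C1)CCC3(OCCO3)C2(C)C | intermediate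
7 | 6,6-ethylenedioxy-5,5-dimethyl-3,4,5,6,7,8-hexahydronaphthalen-2(1H)-one | O=C1CCC2=C(C1)CCC3(OCCO3)C2(C)C | intermediate
8 | vinylmagnesium bromide | C=C[Mg]Br | starting material
9 | 2-ethenyl-6,6-ethylenedioxy-5,5-dimethyl-1,2,3,4,5,6,7,8-octahydronaphthalen-2-ol (racemic) | C=CC1(O)CCC2=C(C1)CCC3(OCCO3)C2(C)C | intermediate
10 | potassium alkoxide of 9 | C=CC1([O-])CCC2=C(C1)CCC3(OCCO3)C2(C)C.[K+] | intermediate (not isolated)
11 | potassium enolate of 12 (racemic) | C=C1CCC2(OCCO2)C(C)(C)C13CC=C([O-])CC3.[K+] | intermediate (not isolated)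
12 | 4,4-ethylenedioxy-5,5-dimethyl-1-methylidenespiro[5.5]undecan-9-one (achiral) | C=C1CCC2(OCCO2)C(C)(C)C13CCC(=O)CC3 | intermediate
13 | lithium (6S)-4,4-ethylenedioxy-5,5-dimethyl-1-methylidenespiro[5.5]undec-8-en-9-olate | C=C1CCC3(OCCO3)C(C)(C)[C@@]12CC=C([O-])CC2.[Li+] | intermediate (not isolated)
14 | (6S)-4,4-ethylenedioxy-5,5-dimethyl-1-methylidene-9-(trimethylsilyloxy)spiro[5.5]undec-8-ene | C=C1CCC3(OCCO3)C(C)(C)[C@@]12CC=C(O[Si](C)(C)C)CC2 | intermediate
15 | (6S)-4,4-ethylenedioxy-5,5-dimethyl-1-methylidenespiro[5.5]undec-7-en-9-one | C=C1CCC3(OCCO3)C(C)(C)[C@@]12C=CC(=O)CC2 | intermediate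
16 | (bromomethyl)triphenylphosphonium bromide | BrC[P+](c1ccccc1)(c1ccccc1)c1ccccc1.[Br-] | starting material
17 | (6S,9Z)-9-(bromomethylidene)-4,4-ethylenedioxy-5,5-dimethyl-1-methylidenespiro[5.5]undec-7-ene | C=C1CCC3(OCCO3)C(C)(C)[C@@]12C=C/C(=C\Br)CC2 | intermediate
18 | (6S,9Z)-9-(bromomethylidene)-5,5-dimethyl-1-methylidenespiro[5.5]undec-7-en-4-one | C=C1CCC(=O)C(C)(C)[C@@]12C=C/C(=C\Br)CC2 | intermediate
19 | (4S,6S,9Z)-9-(bromomethylidene)-5,5-dimethyl-1-methylidenespiro[5.5]undec-7-en-4-ol | C=C1CC[C@H](O)C(C)(C)[C@@]12C=C/C(=C\Br)CC2 | intermediate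
20 | (4R,6S,9Z)-4-bromo-9-(bromomethylidene)-5,5-dimethyl-1-methylidenespiro[5.5]undec-7-ene | C=C1CC[C@@H](Br)C(C)(C)[C@@]12C=C/C(=C\Br)CC2 | target

Total step count: 12. Longest linear sequence: 12 steps (from 1 to 20).

**Steps most likely to fail, in order of risk**

Step 12. Rear-side attack of bromide at C4 is slowed by the adjacent gem-dimethyl carbon and the spiro carbon beyond it. Ionisation of the activated alcohol with methyl migration from C5, or loss of a C3 proton to give the alkene, may therefore outrun substitution. The fallback sets out from ketone 18 and comes back at target 20, replacing steps 11 and 12; C4 is then set by hydrogen-atom delivery under substrate control instead of by SN2 inversion. Ketone 18 is condensed with hydrazine hydrate (EtOH, 80 °C) to (6S,9Z)-9-(bromomethylidene)-5,5-dimethyl-1-methylidenespiro[5.5]undec-7-en-4-one hydrazone F1. Oxidative bromination with CuBr2 and Et3N in MeOH should give (6S,9Z)-4,4-dibromo-9-(bromomethylidene)-5,5-dimethyl-1-methylidenespiro[5.5]undec-7-ene F2 with loss of nitrogen. One bromine is then removed with Bu3SnH (1 equiv) and Et3B/air in toluene at −78 °C, which should leave the vinylic bromide alone. This would give 20 together with its C4 epimer, (4S,6S,9Z)-4-bromo-9-(bromomethylidene)-5,5-dimethyl-1-methylidenespiro[5.5]undec-7-ene F3, to be separated by chromatography.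

Step 6. Alkoxide 10 may fragment heterolytically into a vinyl ketone and an allyl anion, which can recombine at C12 (a [1,3] shift to an eight-membered ketone) or be quenched by proton transfer. The crowding at C6 may also stop the shift altogether. The fallback sets out from carbinol 9 and comes back at ketone 12; it removes the alkoxide and with it the ionic fragmentation channel. Carbinol 9 is silylated (Me3SiCl, imidazole, DMF) to 2-ethenyl-6,6-ethylenedioxy-5,5-dimethyl-2-(trimethylsilyloxy)-1,2,3,4,5,6,7,8-octahydronaphthalene F4. A neutral thermal siloxy-Cope rearrangement (flash vacuum pyrolysis, or a base-washed sealed tube at about 280–320 °C) should then form the same C6–C11 bond and give racemic 4,4-ethylenedioxy-5,5-dimethyl-1-methylidene-9-(trimethylsilyloxy)spiro[5.5]undec-8-ene F5. Methanolysis (K2CO3, MeOH) returns 12.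

Step 9. The olefination may show poor geometric selectivity, or favour the 9E isomer, because the two α-carbons of the enone differ only as a planar CH and a CH2. The fallback sets out from enone 15 and comes back at 17. Dibromomethylenation (Ph3P+CHBr2 Br−, KOtBu, THF) gives (6S)-9-(dibromomethylidene)-4,4-ethylenedioxy-5,5-dimethyl-1-methylidenespiro[5.5]undec-7-ene F6. Hydrogenolysis with Bu3SnH and Pd(PPh3)4 (cat.) then removes the more accessible bromine. This puts hydrogen where the Wittig reaction puts bromine, so its geometric preference is the opposite one and it should favour 9Z exactly when the Wittig reaction favours 9E.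

**Further compounds**
F1 | step 12 | (6S,9Z)-9-(bromomethylidene)-5,5-dimethyl-1-methylidenespiro[5.5]undec-7-en-4-one hydrazone | C=C1CCC(=NN)C(C)(C)[C@@]12C=C/C(=C\Br)CC2
F2 | step 12 | (6S,9Z)-4,4-dibromo-9-(bromomethylidene)-5,5-dimethyl-1-methylidenespiro[5.5]undec-7-ene | C=C1CCC(Br)(Br)C(C)(C)[C@@]12C=C/C(=C\Br)CC2
F3 | step 12 | (4S,6S,9Z)-4-bromo-9-(bromomethylidene)-5,5-dimethyl-1-methylidenespiro[5.5]undec-7-ene | C=C1CC[C@H](Br)C(C)(C)[C@@]12C=C/C(=C\Br)CC2
F4 | step 6 | 2-ethenyl-6,6-ethylenedioxy-5,5-dimethyl-2-(trimethylsilyloxy)-1,2,3,4,5,6,7,8-octahydronaphthalene (racemic) | C=CC1(O[Si](C)(C)C)CCC2=C(C1)CCC3(OCCO3)C2(C)C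
F5 | step 6 | 4,4-ethylenedioxy-5,5-dimethyl-1-methylidene-9-(trimethylsilyloxy)spiro[5.5]undec-8-ene (racemic) | C=C1CCC2(OCCO2)C(C)(C)C13CC=C(O[Si](C)(C)C)CC3
F6 | step 9 | (6S)-9-(dibromomethylidene)-4,4-ethylenedioxy-5,5-dimethyl-1-methylidenespiro[5.5]undec-7-ene | C=C1CCC3(OCCO3)C(C)(C)[C@@]12C=CC(=C(Br)Br)CC2
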